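# Proposed synthesis of CNP0224452.2 by double conjugate arylation of a Stobbe diene diester

## The problem

Compound 21 is a resveratrol tetramer (C56H42O12) built on the four-carbon chain C1–C2–C3–C4, in which C1 and C4 each carry a 4-hydroxyphenyl group and a resorcinol ring (ring B on C1, ring B′ on C4), while C3 and C2 each carry the benzo ring (ring C on C3, ring C′ on C2) of a trans-2-aryl-2,3-dihydrobenzofuran. Ring B is bonded through its second ortho carbon to furan C3 of the benzofuran on ring C, so that C1, two carbons of ring B, furan C3, two carbons of ring C, C3 and C2 close an eight-membered ring; the other half closes in the same way through C4, ring B′, ring C′ and C2, and the two eight-membered rings share the C2–C3 bond. There are eight stereocentres: C1 (R), C2 (S), C3 (R) and C4 (R), with furan C3 and furan C2 (R,R) in the half holding C1 and (S,S) in the half holding C4. Apart from C1 and C4 the two halves are mirror images, so C1 and C4 form the only like pair, neither can be relayed from the other by substrate control, and a chiral reagent has to set both. The other six centres are local relationships (trans fusion at C2–C3, trans furans, each furan C3–H syn to the C–H of the chain carbon on the other ortho position of its ring C) that can be left to substrate or thermodynamic control; because C1 and C4 are like, there is only one trans-fused C2/C3 diastereomer, and it is the one in 21. The ten phenols are prone to oxidation and are carried as methyl ethers, the 2-aryl-dihydrobenzofuran C–O bonds ionise in acid and should be made last, and the resorcinol rings are strong nucleophiles, so every electrophilic ring closure needs its regiochemistry secured. The enabling feature is that C1–C2–C3–C4, with one carbon substituent on each of C2 and C3 and two aryl groups on each of C1 and C4, is the skeleton of a 2,3-bis(arylmethylidene)succinate whose β-carbons are C1 and C4. Ring B is attached to C1 through the carbon ortho and para to its two oxygens, which is exactly where 2,4-dimethoxyphenylboronic acid 5 carries boron.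

## Retrosynthesis

**21 to 20.** The two furan O–C2 bonds and all methyl ethers are cut last. Bis-carbinol 20 has a 4-methoxyphenyl carbinol next to each furan C3 and a methoxy group on the neighbouring ring C carbon. BBr3 is asked to ionise each carbinol, let the ortho-methoxy oxygen close the five-membered ring with loss of its methyl group, and then strip the remaining ten methyl ethers. Making the furans earlier would expose the acid-labile benzylic ethers to several further steps.

**20 to 18 and 19.** The two furan C2–aryl bonds are cut to dialdehyde 18 and two molecules of the commercial Grignard reagent 19. The carbinol configuration is of no consequence because it is ionised in the next step.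

**18 to 16.** The furan C3–furan C2 bonds are cut by a one-carbon homologation of diketone 16 at both carbonyl groups, through the bis-spiroepoxide 17. A 4-methoxybenzyl nucleophile added directly to 16 would save a step, but the ketones carry three ortho substituents and sit in eight-membered rings; a small sulfonium ylide is the safer nucleophile.

**16 to 9 and 14.** In each eight-membered ring the two bonds to ring C are cut (C3–aryl and carbonyl–aryl, and likewise C2–aryl and carbonyl–aryl in the other half). This reduces 16 to the tetracenedione 9 and two molecules of 3,5-dimethoxybenzyne 15, each released from one molecule of silyl triflate 14. The cut turns both eight-membered rings into six-membered ones, so no medium-ring cyclisation is needed. The natural regiochemistry of the aryne matches: the enolate carbon bonds to the aryne carbon remote from methoxy, and the oxygen-flanked carbon bonds to the carbonyl. The forward step asks a ketone bis-enolate without β-keto ester activation to undergo aryne insertion twice; this is the least precedented step of the route.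

**9 to 8 to 7.** The ring B–carbonyl bonds are cut (double Friedel–Crafts acylation). The position to be acylated is meta to both methoxy groups of ring B. A plain 4-methoxyphenyl group on the same carbon would cyclise at least as readily. The 4-oxyphenyl rings are therefore carried as 3,5-dibromo-4-methoxyphenyl groups, in which both positions ortho to the benzylic carbon are flanked by bromine. The bromines are removed by hydrogenolysis (8 to 9) once the rings are closed. Diacid 7 is an open-chain succinic acid.

**7 to 6 to 4 and 5.** Saponification leads back to diester 6. The C1–ring B and C4–ring B′ bonds are then cut to diene diester 4 and two molecules of boronic acid 5. The two benzylidene units of 4 are equivalent, so a catalyst that selects one enantioface gives the like C1/C4 pair directly. The electron-poor dibromoaryl groups also make 4 a better acceptor than the bis(4-methoxybenzylidene) compound would be.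

**4 to 3 to 1 and 2.** The two C=C bonds are cut by a double Stobbe condensation of dimethyl succinate 1 with two molecules of aldehyde 2, followed by esterification of diacid 3.

**14 to 11 to 10.** The aryne precursor comes from 3,5-dimethoxyphenol 10 by ortho-bromination to 11, then O-silylation (12), bromine–lithium exchange with silyl migration to carbon (13) and triflation.

## Roads not taken

**Alternative 1:** The cut is at C1–C2 and C2–C3 of one eight-membered ring. The seven-membered ampelopsin-type ketone A2 would be homologated with the benzofuranyl diazomethane A3 under Sc(OTf)3. Loss of nitrogen with 1,2-shift of the diarylmethine C1 would give the eight-membered ketone A1, which carries the benzofuran on C2.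

- Merits: it joins two dimer-sized pieces, the ring system of A2 is of a known type, and Lewis-acid-catalysed ring expansion of cyclic ketones with aryldiazomethanes is an established reaction class.
- Weak points: the aryl carbon of ring C can migrate in place of C1; A3 is an electron-rich, labile diazo compound; and A1 contains only one of the two eight-membered rings. After the key step, C3 still has to be bonded to C4, ring B′ introduced, the second eight-membered ring closed onto the benzofuran, and the benzofuran reduced to the trans-dihydrobenzofuran. C4 would be set late under substrate control, which favours the mirror relationship with C1.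
- Comparison: Alternative 1 is more convergent and its key step is better precedented than step 9 of the chosen plan. The chosen plan sets C1 and C4 together by one catalyst and leaves fewer skeletal bonds after its key step.

**Alternative 2:** Here the aryne supplies ring B. The meso chrysene bis(β-keto ester) A5, enolised by CsF, would take up two molecules of aryne 15, each inserting into a C(=O)–C(CO2Me) bond, to give the meso diketo diester A4 with both eight-membered rings.

- Merits: β-keto esters are the proven substrate class for aryne insertion, both medium rings form in one step, and no asymmetric catalysis is needed to reach A4.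
- Weak points: in A4, C1 and C4 are mirror-related ketones. Each must gain a 4-oxyphenyl group and a hydrogen with the same absolute sense, so a reagent has to override the substrate at one of the two sites on a congested diaryl ketone. The ester groups must also be elaborated to the furan C2 carbons.
- Comparison: for ring construction Alternative 2 is better founded than the chosen plan, whose aryne step has no β-keto ester activation. The chosen plan sets against this that its symmetry-breaking event happens at step 3 on an open-chain diene with two equivalent reaction sites and no substrate bias to fight.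

**Alternative 3:** The C1–aryl and C4–aryl bonds are cut last. The meso bis(ortho-hydroxybenzylic alcohol) A7 would ionise twice to ortho-quinone methides under a chiral biphenol catalyst and accept a 4-methoxyphenyl group from boronic acid A8 at each exocyclic carbon, giving A6.

- Merits: the only non-mirror element is installed on the finished skeleton, and biphenol-catalysed boronate additions to ortho-quinone methides are known.
- Weak points: A7 already contains both eight-membered rings and both furans, so the whole meso skeleton must be built first, probably by a route like Alternative 2. The two reacting carbons lie inside folded eight-membered rings, and the catalyst must add with the same absolute sense at two enantiotopic sites, so one addition is mismatched with the ring's own facial bias. A failure would come at the last stage.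
- Comparison: in stereochemical logic Alternative 3 is at least as clean as the chosen plan and would be shorter after the skeleton. The chosen plan tests its catalyst-controlled step early on cheap material, but must then carry C1 and C4 through the ring-forming steps and control six further centres by substrate control.

Key step: step 3

Assumption: the enantiomer of the diene ligand is chosen by trial so that it delivers the aryl group to the enantioface that gives the (R) configuration at C1 and C4.

Remark: 6, 7, 8 and 9 are drawn as the C2/C3 isomer that maps directly onto 21. Other C2/C3 epimers are carried along, because both centres are planarised in step 9. Descriptors at C2 and C3 change along the route only because substituent priorities change.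

## Steps

Step 1
Reactants: 1 dimethyl succinate; 2 3,5-dibromo-4-methoxybenzaldehyde (two equivalents)
Product: 3 (2E,3E)-2,3-bis[(3,5-dibromo-4-methoxyphenyl)methylidene]butanedioic acid
Conditions: NaOMe, MeOH, reflux; then aq. HCl
Reagents that add atoms: none
Why: Double Stobbe condensation; each aldol adduct lactonises onto the neighbouring ester and opens by E1cB elimination to the carboxylate, which gives the (E,E) diene diacid directly, as is usual for aromatic aldehydes with excess alkoxide.

Step 2
Reactants: 3 (2E,3E)-2,3-bis[(3,5-dibromo-4-methoxyphenyl)methylidene]butanedioic acid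
Product: 4 dimethyl (2E,3E)-2,3-bis[(3,5-dibromo-4-methoxyphenyl)methylidene]butanedioate
Conditions: MeI (3 equiv), K2CO3 (3 equiv), DMF, rt
Reagents that add atoms: iodomethane (two equivalents), CI
Why: Carboxylate O-alkylation of both acid groups avoids acid and heat, so the diene geometry is kept.

Step 3
Reactants: 4 dimethyl (2E,3E)-2,3-bis[(3,5-dibromo-4-methoxyphenyl)methylidene]butanedioate; 5 2,4-dimethoxyphenylboronic acid (two equivalents)
Product: 6 dimethyl (2R,3S)-2,3-bis[(R)-(3,5-dibromo-4-methoxyphenyl)(2,4-dimethoxyphenyl)methyl]butanedioate
Conditions: [RhCl(C2H4)2]2 (5 mol%), 2,5-diphenylbicyclo[2.2.2]octa-2,5-diene (11 mol%, enantiomer giving 6 with both diarylmethyl carbons R), aq. KOH (0.2 equiv), 1,4-dioxane/H2O 10:1, 60 °C; 5 charged in excess (6 equiv in all) in portions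
Reagents that add atoms: none
Why: Rhodium-catalysed asymmetric conjugate addition of an arylboronic acid (Hayashi–Miyaura type) with a chiral diene ligand, the closest known class being β-aryl unsaturated esters: the boronic acid transmetalates to a hydroxo complex of monovalent rhodium, the aryl–rhodium bond adds across one enoate with aryl going to the β-carbon, and the oxa-π-allyl rhodium enolate is hydrolysed at the α-carbon, returning the hydroxo complex. The cycle then repeats at the second benzylidene unit with a second molecule of 5, so the step forms the C1–ring B and C4–ring B′ bonds and closes no ring. C1 and C4 are set by the ligand alone; the two enoates of 4 are equivalent, so the same enantioface is selected twice and the like (R,R) pair results. C2 and C3 are set on protonation under substrate control and are of no lasting consequence, since they are α to carbonyl groups until step 9 and are planarised there. The step needs α-protonation of the first enolate rather than γ-protonation through the adjacent alkene, and addition to both hindered α-substituted enoates. The electron-poor dibromoaryl groups raise the electrophilicity of the β-carbons, the two enoate planes are twisted out of conjugation so each reacts as an isolated cinnamate, and portionwise excess of 5 offsets its protodeboronation. Aryl bromides are not attacked by monovalent rhodium under these conditions.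

Step 4
Reactants: 6 dimethyl (2R,3S)-2,3-bis[(R)-(3,5-dibromo-4-methoxyphenyl)(2,4-dimethoxyphenyl)methyl]butanedioate
Product: 7 (2R,3S)-2,3-bis[(R)-(3,5-dibromo-4-methoxyphenyl)(2,4-dimethoxyphenyl)methyl]butanedioic acid
Conditions: KOH, THF/MeOH/H2O, 70 °C; then aq. HCl
Reagents that add atoms: potassium hydroxide, [K+].[OH-]
Why: Ester saponification; epimerisation at C2 or C3 is tolerated and C1 and C4 are not acidic enough to be touched.

Step 5
Reactants: 7 (2R,3S)-2,3-bis[(R)-(3,5-dibromo-4-methoxyphenyl)(2,4-dimethoxyphenyl)methyl]butanedioic acid
Product: 8 (5aS,6R,11aR,12R)-6,12-bis(3,5-dibromo-4-methoxyphenyl)-1,3,7,9-tetramethoxy-5a,6,11a,12-tetrahydrotetracene-5,11-dione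
Conditions: P2O5 in MeSO3H (1:10 w/w), 50 °C
Reagents that add atoms: none
Why: Double intramolecular Friedel–Crafts acylation; each carboxyl closes a six-membered ring onto the dimethoxyphenyl ring of the remote diarylmethyl carbon (the tetralone mode, preferred over the five-ring mode as with arylmethylsuccinic acids) at the position meta to both methoxy groups, as in the classical route to 5,7-dimethoxy-1-tetralone. The dibromoaryl ring is strongly disfavoured as a competitor because both of its open positions lie between the benzylic carbon and a bromine.

Step 6
Reactants: 8 (5aS,6R,11aR,12R)-6,12-bis(3,5-dibromo-4-methoxyphenyl)-1,3,7,9-tetramethoxy-5a,6,11a,12-tetrahydrotetracene-5,11-dione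
Product: 9 (5aS,6R,11aR,12R)-1,3,7,9-tetramethoxy-6,12-bis(4-methoxyphenyl)-5a,6,11a,12-tetrahydrotetracene-5,11-dione
Conditions: H2 (1 atm), Pd/C, Et3N, EtOAc/MeOH, rt
Reagents that add atoms: none
Why: Hydrogenolysis of aryl bromides over Pd/C with an amine base is much faster than reduction of the aryl ketones; removing the halogens here keeps them out of the strongly basic and organolithium steps that follow.

Step 7
Reactants: 10 3,5-dimethoxyphenol
Product: 11 2-bromo-3,5-dimethoxyphenol
Conditions: NBS, CH2Cl2, –78 °C to rt
Reagents that add atoms: N-bromosuccinimide, O=C1CCC(=O)N1Br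
Why: Electrophilic bromination ortho to the hydroxyl group, the less hindered of the two activated positions; any 4-bromo isomer is removed by chromatography.

Step 8
Reactants: 11 2-bromo-3,5-dimethoxyphenol
Product: 14 3,5-dimethoxy-2-(trimethylsilyl)phenyl trifluoromethanesulfonate, via silyl ether 12 (not isolated), via lithium phenolate 13 (not isolated)
Conditions: HMDS, THF, 70 °C; then n-BuLi, THF, –78 °C; then Tf2O, –78 °C to rt
Reagents that add atoms: hexamethyldisilazane, C[Si](C)(C)N[Si](C)(C)C; trifluoromethanesulfonic anhydride, O=S(=O)(OS(=O)(=O)C(F)(F)F)C(F)(F)F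
Why: Standard one-pot route to ortho-silylaryl triflates: O-silylation, bromine–lithium exchange with 1,3-migration of silicon from oxygen to carbon (retro-Brook), then O-triflation of the phenolate.

Step 9
Reactants: 9 (5aS,6R,11aR,12R)-1,3,7,9-tetramethoxy-6,12-bis(4-methoxyphenyl)-5a,6,11a,12-tetrahydrotetracene-5,11-dione; 14 3,5-dimethoxy-2-(trimethylsilyl)phenyl trifluoromethanesulfonate (two equivalents)
Product: 16 (1R,2S,3R,4R)-diketone with both eight-membered rings (trans-fused at C2–C3; each ring holds a diaryl ketone between ring B and ring C; all oxygens as methyl ethers), via 3,5-dimethoxybenzyne 15 (not isolated)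
Conditions: KH (2.5 equiv), 18-crown-6, THF, 0 °C to rt; then 14 (3 equiv charged), KF (6 equiv), THF, 0 °C to rt; then aq. NH4Cl
Reagents that add atoms: none
Why: Proposed new method: each enolate of the dipotassium bis-enolate of 9 should add through its α-carbon to the carbon of one molecule of aryne 15 remote from methoxy, the aryl anion formed next to methoxy can then only attack the ketone it has just regenerated (the other carbonyl is still an enolate), and the benzocyclobutenoxide fragments to a ring-enlarged ketone whose benzylic anion is stabilised as an ortho-quinodimethane enolate, so that two aryne units are inserted in all. The closest known reactions are the acyl-alkylation of arynes with β-keto esters and the two-carbon ring enlargement of cycloalkanone enolates by arynes; neither has been shown on a tetrasubstituted aryl ketone enolate. C2 and C3 are set on protonation and stay epimerisable through the same dienolates, so the single trans-fused isomer is expected to be reachable by base equilibration.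

Step 10
Reactants: 16 (1R,2S,3R,4R)-diketone with both eight-membered rings
Product: 18 dialdehyde (each ketone carbon of 16 now CH–CHO; 1R,2S,3R,4R; formyl-bearing carbon R in the half holding C1 and S in the half holding C4), via bis-spiroepoxide 17 (not isolated)
Conditions: Me3S+ I– (4 equiv), n-BuLi, THF, 0 °C to rt; then ZnI2 (cat.), toluene, rt
Reagents that add atoms: trimethylsulfonium iodide (two equivalents), C[S+](C)C.[I-]
Why: Corey–Chaykovsky epoxidation of both ketones followed by Meinwald rearrangement; the small ylide reaches the tri-ortho-substituted ketones, and the diaryl-stabilised cation from epoxide opening takes a 1,2-hydride shift to the aldehyde. The new furan C3 centres are α to the formyl groups and doubly benzylic, so they equilibrate; each is expected to settle with its hydrogen syn to the hydrogen of the chain carbon on the other ortho position of ring C, a local preference that is the same in both halves.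

Step 11
Reactants: 18 dialdehyde; 19 (4-methoxyphenyl)magnesium bromide (two equivalents)
Product: 20 bis-carbinol (each formyl group of 18 now CH(OH)(4-methoxyphenyl); carbinol centres as a mixture)
Conditions: 19 (4 equiv charged), THF, –78 to 0 °C; then H2O
Reagents that add atoms: none
Why: Grignard addition to both aldehydes at low temperature to limit enolisation; the carbinol configuration is irrelevant because both centres are ionised in step 12.

Step 12
Reactants: 20 bis-carbinol
Product: 21 CNP0224452.2
Conditions: BBr3 (excess), CH2Cl2, –78 °C to rt; then MeOH, H2O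
Reagents that add atoms: none
Why: Demethylative cyclisation with BBr3: each 4-methoxybenzylic carbinol ionises, the ortho-methoxy oxygen of ring C closes the five-membered ring, and bromide removes the methyl group from the oxonium ion; the remaining ten methyl ethers are then cleaved. The 2,3-trans arrangement follows from closure anti to the ring B substituent on furan C3, and from the reversibility of the benzylic C–O bond under the conditions.

## Compound list

1 | dimethyl succinate | COC(=O)CCC(=O)OC | starting material
2 | 3,5-dibromo-4-methoxybenzaldehyde | COc1c(Br)cc(C=O)cc1Br | starting material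
3 | (2E,3E)-2,3-bis[(3,5-dibromo-4-methoxyphenyl)methylidene]butanedioic acid | OC(=O)/C(=C/c1cc(Br)c(OC)c(Br)c1)C(=C/c1cc(Br)c(OC)c(Br)c1)\C(=O)O | intermediate
4 | dimethyl (2E,3E)-2,3-bis[(3,5-dibromo-4-methoxyphenyl)methylidene]butanedioate | COC(=O)/C(=C/c1cc(Br)c(OC)c(Br)c1)C(=C/c1cc(Br)c(OC)c(Br)c1)\C(=O)OC | intermediate
5 | 2,4-dimethoxyphenylboronic acid | COc1ccc(B(O)O)c(OC)c1 | starting material
6 | dimethyl (2R,3S)-2,3-bis[(R)-(3,5-dibromo-4-methoxyphenyl)(2,4-dimethoxyphenyl)methyl]butanedioate | COc1c(Br)cc(cc1Br)[C@H](c1ccc(OC)cc1OC)[C@@H](C(=O)OC)[C@@H](C(=O)OC)[C@H](c1cc(Br)c(OC)c(Br)c1)c1ccc(OC)cc1OC | intermediate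
7 | (2R,3S)-2,3-bis[(R)-(3,5-dibromo-4-methoxyphenyl)(2,4-dimethoxyphenyl)methyl]butanedioic acid | COc1c(Br)cc(cc1Br)[C@H](c1ccc(OC)cc1OC)[C@@H](C(=O)O)[C@@H](C(=O)O)[C@H](c1cc(Br)c(OC)c(Br)c1)c1ccc(OC)cc1OC | intermediate
8 | (5aS,6R,11aR,12R)-6,12-bis(3,5-dibromo-4-methoxyphenyl)-1,3,7,9-tetramethoxy-5a,6,11a,12-tetrahydrotetracene-5,11-dione | COc1c(Br)cc(cc1Br)[C@@H]1c2c(OC)cc(OC)cc2C(=O)[C@H]2[C@H](c3cc(Br)c(OC)c(Br)c3)c3c(OC)cc(OC)cc3C(=O)[C@H]12 | intermediate
9 | (5aS,6R,11aR,12R)-1,3,7,9-tetramethoxy-6,12-bis(4-methoxyphenyl)-5a,6,11a,12-tetrahydrotetracene-5,11-dione | COc1ccc(cc1)[C@@H]1c2c(OC)cc(OC)cc2C(=O)[C@H]2[C@H](c3ccc(OC)cc3)c3c(OC)cc(OC)cc3C(=O)[C@H]12 | intermediate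
10 | 3,5-dimethoxyphenol | COc1cc(O)cc(OC)c1 | starting material
11 | 2-bromo-3,5-dimethoxyphenol | COc1cc(O)c(Br)c(OC)c1 | intermediate
12 | (2-bromo-3,5-dimethoxyphenoxy)trimethylsilane | COc1cc(O[Si](C)(C)C)c(Br)c(OC)c1 | intermediate
13 | lithium 3,5-dimethoxy-2-(trimethylsilyl)phenolate | COc1cc([O-])c([Si](C)(C)C)c(OC)c1.[Li+] | intermediate
14 | 3,5-dimethoxy-2-(trimethylsilyl)phenyl trifluoromethanesulfonate | COc1cc(OS(=O)(=O)C(F)(F)F)c([Si](C)(C)C)c(OC)c1 | intermediate
15 | 3,5-dimethoxybenzyne (1,2-didehydro-3,5-dimethoxybenzene) | COC1=CC(OC)=CC#C1 | intermediate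
16 | (1R,2S,3R,4R)-diketone: chain C1–C4 with 4-methoxyphenyl on C1 and C4; ring B (2,4-dimethoxy) links C1 to a ketone carbon, which is bonded to ring C (dimethoxy) whose other ortho carbon holds C3; ring B′, ketone and ring C′ link C4 to C2 in the same way; rings trans-fused at C2–C3 | COc1ccc([C@@H]2c3c(OC)cc(OC)cc3C(=O)c3c(OC)cc(OC)cc3[C@H]3[C@H](c4ccc(OC)cc4)c4c(OC)cc(OC)cc4C(=O)c4c(OC)cc(OC)cc4[C@H]23)cc1 | intermediate
17 | bis-spiroepoxide of 16 (each C=O replaced by a spiro-oxirane; spiro centres unassigned) | COc1ccc([C@@H]2c3c(OC)cc(OC)cc3C3(CO3)c3c(OC)cc(OC)cc3[C@H]3[C@H](c4ccc(OC)cc4)c4c(OC)cc(OC)cc4C4(CO4)c4c(OC)cc(OC)cc4[C@H]23)cc1 | intermediate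
18 | dialdehyde: 16 with each ketone carbon as CH–CHO (1R,2S,3R,4R; formyl-bearing carbon R in the half holding C1, S in the half holding C4) | COc1ccc([C@@H]2c3c(OC)cc(OC)cc3[C@@H](C=O)c3c(OC)cc(OC)cc3[C@H]3[C@H](c4ccc(OC)cc4)c4c(OC)cc(OC)cc4[C@H](C=O)c4c(OC)cc(OC)cc4[C@H]23)cc1 | intermediate
19 | (4-methoxyphenyl)magnesium bromide | COc1ccc([Mg]Br)cc1 | starting material
20 | bis-carbinol: 18 with each CHO as CH(OH)(4-methoxyphenyl); carbinol centres unassigned | COc1ccc([C@@H]2c3c(OC)cc(OC)cc3[C@@H](C(O)c3ccc(OC)cc3)c3c(OC)cc(OC)cc3[C@H]3[C@H](c4ccc(OC)cc4)c4c(OC)cc(OC)cc4[C@H](C(O)c4ccc(OC)cc4)c4c(OC)cc(OC)cc4[C@H]23)cc1 | intermediate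
21 | CNP0224452.2 | Oc1ccc([C@@H]2c3c(O)cc(O)cc3[C@@H]3c4c(cc(O)cc4[C@H]4[C@H](c5ccc(O)cc5)c5c(O)cc(O)cc5[C@H]5c6c(cc(O)cc6[C@H]24)O[C@@H]5c2ccc(O)cc2)O[C@H]3c2ccc(O)cc2)cc1 | target

## Step count and risk

Total: 12 steps. Longest linear sequence: 10 steps (steps 1–6 and 9–12); steps 7 and 8 prepare the aryne precursor.

**Step 9 (double aryne ring expansion).**
- What may go wrong: O-arylation or simple proton transfer in place of C-arylation at the crowded tetrasubstituted enolate carbon; protonation of the aryl anion before it closes onto the ketone; a second arylation of the first-formed benzylic anion; kinetic protonation giving a cis ring fusion. The cause is that the enolate lacks the second acceptor group that makes β-keto esters reliable partners.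
- Fallback, from 9 back to 16: palladium-catalysed α-arylation of both ketones with 1-bromo-3,5-dimethoxybenzene (Pd(OAc)2, t-Bu3P, NaOt-Bu, toluene) would give the bis(α-aryl) diketone F1. Cleavage of the now non-enolisable ketones toward the benzylic carbanion (KOt-Bu, H2O, Haller–Bauer type) would give the ring B dicarboxylic acid F2, with 3,5-dimethoxyphenyl groups on C2 and C3. Double Friedel–Crafts acylation (P2O5 in MeSO3H) at the ring C carbon ortho and para to the methoxy groups would then close both eight-membered rings to 16.

**Step 3 (key step).**
- What may go wrong: γ-protonation of the first rhodium enolate through the neighbouring alkene, which moves the double bond to C2=C3 and ends the sequence; no addition to the second, very hindered α-substituted enoate; protodeboronation of 5 outrunning transmetalation. The cause is that α-substituted β-aryl enoates are slow acceptors for aryl–rhodium species.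
- Fallback, from 3 back to 7: DCC/DMAP coupling of 3 with enantiopure 4-phenyl-1,3-oxazolidin-2-one, of the sense that sets C1 and C4 as (R), would give the bis-imide F3. Copper-mediated conjugate addition of (2,4-dimethoxyphenyl)magnesium bromide (CuBr·SMe2, THF) under auxiliary control would give the bis-adduct F4. LiOH/H2O2 would release diacid 7.

**Step 10 (homologation).**
- What may go wrong: no addition of the ylide to the tri-ortho-substituted ketones in the eight-membered rings; epimerisation of the formyl-bearing centres to the wrong furan C3 configuration.
- Fallback, from 16 back to 18: methylenation with Cp2TiMe2 (toluene, 70 °C) would give the bis(1,1-diarylalkene) F5. Hydroboration–oxidation (BH3·THF; then NaOH, H2O2) would give the bis(primary alcohol) F6. Dess–Martin oxidation would give 18.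

**Step 12 (cyclisation and global demethylation).**
- What may go wrong: Friedel–Crafts capture of the benzylic cations by a resorcinol ring; loss of the furan C3 proton from the cation toward a conjugated triarylethylene; reversible opening of the new 2-aryl-dihydrobenzofurans under BBr3 with loss of the trans relationship; incomplete demethylation. The cause is that ring closure and deprotection run through the same cationic manifold.
- Fallback, from 16 to 21: BCl3 would remove only the methyl groups ortho to the ketones (chelation), giving the bis(ortho-hydroxyaryl) diketone F7. NaBH4 would give the bis(ortho-hydroxybenzhydrol) F8. Base-induced ortho-quinone methide formation and formal [4+1] annulation with the ylide of (4-methoxybenzyl)dimethylsulfonium bromide F10 (made from 4-methoxybenzyl bromide and dimethyl sulfide; Cs2CO3, CH2Cl2) would give the deca-O-methyl ether F9 with both trans furans in place. Non-acidic demethylation with NaSEt (DMF, 140 °C) would give 21.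

## Further compounds

F1 | step 9 | bis(α-aryl) diketone: 9 with a 3,5-dimethoxyphenyl group on each ketone α-carbon (new quaternary centres unassigned) | COc1ccc(cc1)[C@@H]1c2c(OC)cc(OC)cc2C(=O)C2(c3cc(OC)cc(OC)c3)[C@H](c3ccc(OC)cc3)c3c(OC)cc(OC)cc3C(=O)C12c1cc(OC)cc(OC)c1
F2 | step 9 | (1R,2S,3R,4R)-2,3-bis(3,5-dimethoxyphenyl)-1,4-bis(4-methoxyphenyl)butane-1,4-diyl bis(3,5-dimethoxybenzoic acid), each benzoic acid attached to the chain through its C2 | COc1ccc(cc1)[C@H](c1c(OC)cc(OC)cc1C(=O)O)[C@@H](c1cc(OC)cc(OC)c1)[C@@H](c1cc(OC)cc(OC)c1)[C@H](c1ccc(OC)cc1)c1c(OC)cc(OC)cc1C(=O)O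
F3 | step 3 | bis-imide of 3 with 4-phenyl-1,3-oxazolidin-2-one (auxiliary drawn without its configuration here and in F4) | O=C1OCC(c2ccccc2)N1C(=O)/C(=C/c1cc(Br)c(OC)c(Br)c1)C(=C/c1cc(Br)c(OC)c(Br)c1)\C(=O)N1C(c2ccccc2)COC1=O
F4 | step 3 | bis-imide corresponding to 6 (both ester groups replaced by the 4-phenyl-2-oxo-1,3-oxazolidin-3-yl carbonyl unit) | COc1c(Br)cc(cc1Br)[C@H](c1ccc(OC)cc1OC)[C@@H](C(=O)N1C(c2ccccc2)COC1=O)[C@@H](C(=O)N1C(c2ccccc2)COC1=O)[C@H](c1cc(Br)c(OC)c(Br)c1)c1ccc(OC)cc1OC
F5 | step 10 | bis(methylidene) analogue of 16 (each C=O replaced by C=CH2) | COc1ccc([C@@H]2c3c(OC)cc(OC)cc3C(=C)c3c(OC)cc(OC)cc3[C@H]3[C@H](c4ccc(OC)cc4)c4c(OC)cc(OC)cc4C(=C)c4c(OC)cc(OC)cc4[C@H]23)cc1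
F6 | step 10 | bis(hydroxymethyl) compound (each C=O of 16 replaced by CH–CH2OH; new centres unassigned) | COc1ccc([C@@H]2c3c(OC)cc(OC)cc3C(CO)c3c(OC)cc(OC)cc3[C@H]3[C@H](c4ccc(OC)cc4)c4c(OC)cc(OC)cc4C(CO)c4c(OC)cc(OC)cc4[C@H]23)cc1
F7 | step 12 | bis(ortho-hydroxyaryl) diketone (16 with the ring C and ring C′ methoxy groups ortho to the ketones as free hydroxyls) | COc1ccc([C@@H]2c3c(OC)cc(OC)cc3C(=O)c3c(O)cc(OC)cc3[C@H]3[C@H](c4ccc(OC)cc4)c4c(OC)cc(OC)cc4C(=O)c4c(O)cc(OC)cc4[C@H]23)cc1
F8 | step 12 | bis(ortho-hydroxybenzhydrol) (F7 with both ketones reduced; carbinol centres unassigned) | COc1ccc([C@@H]2c3c(OC)cc(OC)cc3C(O)c3c(O)cc(OC)cc3[C@H]3[C@H](c4ccc(OC)cc4)c4c(OC)cc(OC)cc4C(O)c4c(O)cc(OC)cc4[C@H]23)cc1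
F9 | step 12 | deca-O-methyl ether of 21 | COc1ccc([C@@H]2c3c(OC)cc(OC)cc3[C@@H]3c4c(cc(OC)cc4[C@H]4[C@H](c5ccc(OC)cc5)c5c(OC)cc(OC)cc5[C@H]5c6c(cc(OC)cc6[C@H]24)O[C@@H]5c2ccc(OC)cc2)O[C@H]3c2ccc(OC)cc2)cc1
F10 | step 12 | (4-methoxybenzyl)dimethylsulfonium bromide | COc1ccc(C[S+](C)C)cc1.[Br-]
A1 | alternative 1 | eight-membered ketone carrying the benzofuran on C2 | COc1ccc([C@@H]2c3c(OC)cc(OC)cc3[C@@H]3c4c(cc(OC)cc4C(=O)[C@@H]2c2cc(OC)cc4oc(-c5ccc(OC)cc5)cc24)O[C@H]3c2ccc(OC)cc2)cc1
A2 | alternative 1 | seven-membered ampelopsin-type ketone | COc1ccc([C@@H]2c3c(OC)cc(OC)cc3[C@@H]3c4c(cc(OC)cc4C2=O)O[C@H]3c2ccc(OC)cc2)cc1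
A3 | alternative 1 | 4-(diazomethyl)-6-methoxy-2-(4-methoxyphenyl)-1-benzofuran | COc1ccc(-c2cc3c(C=[N+]=[N-])cc(OC)cc3o2)cc1
A4 | alternative 2 | meso diketo diester with both eight-membered rings | O=C1c2c(OC)cc(OC)cc2[C@@H](C(=O)OC)c2c(OCc3ccccc3)cc(OC)cc2[C@H]2C(=O)c3c(OC)cc(OC)cc3[C@H](C(=O)OC)c3c(OCc4ccccc4)cc(OC)cc3[C@H]12
A5 | alternative 2 | meso chrysene bis(β-keto ester) (ester-bearing centres enolisable, unassigned) | O=C1C(C(=O)OC)c2c(OCc3ccccc3)cc(OC)cc2[C@H]2C(=O)C(C(=O)OC)c3c(OCc4ccccc4)cc(OC)cc3[C@H]12
A6 | alternative 3 | octamethyl ether of the target skeleton with two free resorcinol hydroxyls | COc1ccc([C@@H]2c3c(O)cc(OC)cc3[C@@H]3c4c(cc(OC)cc4[C@H]4[C@H](c5ccc(OC)cc5)c5c(O)cc(OC)cc5[C@H]5c6c(cc(OC)cc6[C@H]24)O[C@@H]5c2ccc(OC)cc2)O[C@H]3c2ccc(OC)cc2)cc1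
A7 | alternative 3 | meso bis(ortho-hydroxybenzylic alcohol) (carbinol centres unassigned) | OC2c3c(O)cc(OC)cc3[C@@H]3c4c(cc(OC)cc4[C@H]4C(O)c5c(O)cc(OC)cc5[C@H]5c6c(cc(OC)cc6[C@H]24)O[C@@H]5c2ccc(OC)cc2)O[C@H]3c2ccc(OC)cc2
A8 | alternative 3 | 4-methoxyphenylboronic acid | COc1ccc(B(O)O)cc1
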